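The target is cut at the Z alkene C6=C7 (chain numbered from the lactone carbonyl C1 to the benzylic C15). This alkene sits between two oxygen-bearing carbons: C5, whose oxygen is the ring oxygen of the dihydropyranone (ring A), and the carbinol C9. Joining these two oxygens through one diisopropylsilylene unit lets ring-closing metathesis form C6=C7 inside an eight-membered dioxasilacyclooctene, a ring too small to accommodate a trans alkene. The precursor is the mixed silaketal of a C1–C6 vinyl carbinol already carrying the Z-enoate and a C7–C15 homoallylic alcohol with the C11 and C13 hydroxyls as TBS ethers. Fluoride then frees O5, which closes ring A.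

Key step: step 12

Remark: the target SMILES is read as (5S), C9/C11 syn and C11/C13 anti (9R,11S,13R); structures 18 and 19 match it at every stereocenter and alkene, so nothing needed correcting. TBS = tert-butyldimethylsilyl, Ipc = isopinocampheyl. The descriptor at C11 changes between 7 (6R) and 14–19 (6S) only because CIP priorities change. Ethyl 3-oxo-5-phenylpentanoate, (S)-epichlorohydrin and (+)-Ipc2B(allyl) are taken as purchased.

Step 1
Reactants: 1 ethyl 3-oxo-5-phenylpentanoate
Product: 2 ethyl (3R)-3-hydroxy-5-phenylpentanoate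
Conditions: H2 (4 atm), RuCl2[(R)-BINAP] (0.5 mol%), EtOH, 80 °C
Reagents that add atoms: none
Why: Noyori asymmetric hydrogenation: the ester-chelated ketone is reduced on the face selected by (R)-BINAP, which for 3-oxo esters delivers the (3R)-3-hydroxy ester and so sets C13.

Step 2
Reactants: 2 ethyl (3R)-3-hydroxy-5-phenylpentanoate
Product: 3 tert-butyl (5R)-5-hydroxy-3-oxo-7-phenylheptanoate
Conditions: LiN(iPr)2 (4 equiv), tert-butyl acetate (4 equiv), THF, −78 °C; then 2, −78 → −20 °C
Reagents that add atoms: tert-butyl acetate, CC(=O)OC(C)(C)C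
Why: Crossed Claisen condensation: the excess lithium enolate of tert-butyl acetate acylates on the ethyl ester of the lithium alkoxide of 2 and the product is shielded as its enolate, so the C13 carbinol is carried through unchanged.

Step 3
Reactants: 3 tert-butyl (5R)-5-hydroxy-3-oxo-7-phenylheptanoate
Product: 4 tert-butyl (3S,5R)-3,5-dihydroxy-7-phenylheptanoate
Conditions: Me4NBH(OAc)3 (5 equiv), MeCN/AcOH (1:1), −30 °C
Reagents that add atoms: none
Why: Evans–Saksena reduction: the C13 hydroxyl exchanges onto boron and hydride is delivered intramolecularly through a chair transition state, which sets C11 anti to C13 (3S in 4).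

Step 4
Reactants: 4 tert-butyl (3S,5R)-3,5-dihydroxy-7-phenylheptanoate
Product: 5 tert-butyl (3S,5R)-3,5-bis(tert-butyldimethylsilyloxy)-7-phenylheptanoate
Conditions: TBSCl (3 equiv), imidazole (6 equiv), DMF, rt → 40 °C
Reagents that add atoms: tert-butyldimethylsilyl chloride (TBSCl), CC(C)(C)[Si](C)(C)Cl
Why: Imidazole-mediated silyl ether formation on both secondary hydroxyls, with the tert-butyl ester inert under these conditions.

Step 5
Reactants: 5 tert-butyl (3S,5R)-3,5-bis(tert-butyldimethylsilyloxy)-7-phenylheptanoate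
Product: 6 (3S,5R)-3,5-bis(tert-butyldimethylsilyloxy)-7-phenylheptanal
Conditions: iBu2AlH (1.2 equiv), CH2Cl2, −78 °C; MeOH, then aqueous potassium sodium tartrate
Reagents that add atoms: none
Why: Partial reduction of an ester with iBu2AlH: the tetrahedral aluminium hemiacetal of the hindered tert-butyl ester persists at −78 °C and releases the aldehyde only on work-up, and the silyl ethers and both stereocenters are not affected.

Step 6
Reactants: 6 (3S,5R)-3,5-bis(tert-butyldimethylsilyloxy)-7-phenylheptanal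
Product: 7 (4R,6R,8R)-6,8-bis(tert-butyldimethylsilyloxy)-10-phenyldec-1-en-4-ol
Conditions: (+)-Ipc2B(allyl) (1.5 equiv, 1 M in pentane), Et2O, −78 °C; then NaOH, H2O2, 0 °C → rt
Reagents that add atoms: (+)-B-allyldiisopinocampheylborane, C=CCB([C@H]1C[C@H]2C[C@@H]([C@@H]1C)C2(C)C)[C@H]1C[C@H]2C[C@@H]([C@@H]1C)C2(C)C
Why: Brown allylboration: the reagent derived from (−)-α-pinene adds allyl through a chair Zimmerman–Traxler transition state to the Re face of the aldehyde under reagent control, which sets C9 as (4R) in 7, syn to the C11 silyl ether.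

Step 7
Reactants: 8 (S)-epichlorohydrin [(2S)-2-(chloromethyl)oxirane]
Product: 9 (2S)-1-chloro-5-(trimethylsilyl)pent-4-yn-2-ol
Conditions: trimethylsilylacetylene, n-BuLi, THF, −78 °C; BF3·OEt2; then 8, −78 °C
Reagents that add atoms: trimethylsilylacetylene, C#C[Si](C)(C)C
Why: Yamaguchi–Hirao alkynylation: the lithium acetylide opens the BF3-activated epoxide by SN2 attack at its unsubstituted carbon, so the stereocenter (the future C5) and the chloride are retained.

Step 8
Reactants: 9 (2S)-1-chloro-5-(trimethylsilyl)pent-4-yn-2-ol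
Product: 12 (3S)-hex-1-en-5-yn-3-ol, via silylpropargyl oxirane 10 (not isolated), via silyl enynol 11 (not isolated)
Conditions: Me3S+ I− (4 equiv), n-BuLi (3.8 equiv), THF, −20 °C → rt; then MeOH, K2CO3 (cat.), rt
Reagents that add atoms: trimethylsulfonium iodide, C[S+](C)C.[I-]
Why: Epoxide-to-allylic-alcohol homologation with dimethylsulfonium methylide: the alkoxide of 9 closes to epoxide 10, the ylide opens it at the CH2 terminus and the betaine loses Me2S to give the vinyl carbinol 11 without touching the stereocenter, and methanolysis then removes the alkynyl silyl group.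

Step 9
Reactants: 7 (4R,6R,8R)-6,8-bis(tert-butyldimethylsilyloxy)-10-phenyldec-1-en-4-ol; 13 dichlorodi(propan-2-yl)silane; 12 (3S)-hex-1-en-5-yn-3-ol
Product: 15 {[(4R,6S,8R)-6,8-bis(tert-butyldimethylsilyloxy)-10-phenyldec-1-en-4-yl]oxy}[(3S)-hex-1-en-5-yn-3-yloxy]di(propan-2-yl)silane, via chlorosilyl ether 14 (not isolated)
Conditions: 13 (3 equiv), imidazole, CH2Cl2, 0 °C → rt; excess 13 removed at 0.1 mmHg; then 12 (1.5 equiv), imidazole, DMAP (cat.), CH2Cl2, rt
Reagents that add atoms: none
Why: Stepwise silyl ether formation: 7 can take only one chloride from the excess dichlorosilane, the excess is pumped off, and the small alcohol 12 then displaces the remaining chloride of 14, so the valuable fragment cannot end up in a symmetrical bis-ether and no stereocenter is involved.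

Step 10
Reactants: 15 mixed silaketal with terminal alkyne
Product: 17 methyl (5S)-5-[({[(4R,6S,8R)-6,8-bis(tert-butyldimethylsilyloxy)-10-phenyldec-1-en-4-yl]oxy}di(propan-2-yl)silyl)oxy]hept-6-en-2-ynoate, via lithium acetylide 16 (not isolated)
Conditions: n-BuLi (1.1 equiv), THF, −78 °C; then ClCO2Me, −78 → −20 °C
Reagents that add atoms: methyl chloroformate, COC(=O)Cl
Why: Alkyne carboxylation: the terminal alkyne is the only acidic C–H, and its lithium acetylide is acylated on carbon by methyl chloroformate to install C1, while the hindered silaketal and the silyl ethers tolerate n-BuLi at −78 °C.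

Step 11
Reactants: 17 silaketal ynoate
Product: 18 methyl (2Z,5S)-5-[({[(4R,6S,8R)-6,8-bis(tert-butyldimethylsilyloxy)-10-phenyldec-1-en-4-yl]oxy}di(propan-2-yl)silyl)oxy]hepta-2,6-dienoate
Conditions: H2 (1 atm), Pd/CaCO3 poisoned with Pb(OAc)2 (Lindlar catalyst), quinoline, EtOAc/1-octene (10:1), rt, stopped after 1 equiv H2
Reagents that add atoms: none
Why: Lindlar semihydrogenation: syn addition of H2 to the activated ynoate on poisoned palladium gives the Z-enoate, quinoline and the sacrificial 1-octene keep the two monosubstituted alkenes from being reduced, and lactonization cannot occur because O5 is still bound to silicon.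

Step 12
Reactants: 18 mixed silaketal Z-enoate
Product: 19 methyl (2Z)-4-[(4S,5Z,8R)-8-[(2S,4R)-2,4-bis(tert-butyldimethylsilyloxy)-6-phenylhexyl]-2,2-di(propan-2-yl)-1,3-dioxa-2-silacyclooct-5-en-4-yl]but-2-enoate
Conditions: second-generation Grubbs catalyst (H2IMes)(PCy3)Cl2Ru=CHPh (10 mol%), CH2Cl2 (0.003 M), 40 °C, argon purge
Reagents that add atoms: none
Why: The ruthenium benzylidene exchanges onto the least hindered alkene, the terminal CH2=CH of the C9 allyl group, and the new alkylidene adds across the C5 vinyl group in a [2+2] cycloaddition; cycloreversion of the ruthenacyclobutane forms C6=C7 and expels ethylene, whose loss drives the reaction. The closest known reaction type is temporary-silicon-tethered ring-closing metathesis of mixed bis-alkoxysilanes built from an allylic and a homoallylic alcohol. The one ring closed is the eight-membered 1,3-dioxa-2-silacyclooct-4-ene skeleton, formed by ring-closing alkene metathesis with both new alkene carbons inside the ring. No stereocenter is created, and the only new stereo-element, the alkene geometry, is fixed as Z because an eight-membered ring cannot hold a trans double bond. The step needs site selectivity, secured by the catalyst's preference for the two monosubstituted alkenes over the electron-poor 1,2-disubstituted Z-enoate, and ring closure over oligomerization, secured by high dilution and by the two isopropyl groups on silicon, which favour folded conformers of the tether. The stereocenters at C5, C9, C11 and C13 lie outside the reacting carbons and are not affected.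

Step 13
Reactants: 19 eight-membered cyclic silaketal
Product: 21 (6S)-6-[(1Z,4R,6S,8R)-4,6,8-trihydroxy-10-phenyldec-1-en-1-yl]-5,6-dihydro-2H-pyran-2-one, via seco tetraol ester 20 (not isolated)
Conditions: HF·pyridine, pyridine, THF, 0 °C → rt; then PPTS (cat.), CH2Cl2, rt
Reagents that add atoms: none
Why: Fluoride-mediated desilylation followed by lactonization: HF·pyridine cleaves the silaketal and both TBS ethers, and the freed C5 hydroxyl, held next to the ester by the Z-C2=C3 alkene, closes ring A by acid-catalysed transesterification with loss of methanol, leaving all four stereocenters as set.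

Compound list
1 | ethyl 3-oxo-5-phenylpentanoate | CCOC(=O)CC(=O)CCc1ccccc1 | starting material
2 | ethyl (3R)-3-hydroxy-5-phenylpentanoate | CCOC(=O)C[C@H](O)CCc1ccccc1 | intermediate
3 | tert-butyl (5R)-5-hydroxy-3-oxo-7-phenylheptanoate | CC(C)(C)OC(=O)CC(=O)C[C@H](O)CCc1ccccc1 | intermediate
4 | tert-butyl (3S,5R)-3,5-dihydroxy-7-phenylheptanoate | CC(C)(C)OC(=O)C[C@@H](O)C[C@H](O)CCc1ccccc1 | intermediate
5 | tert-butyl (3S,5R)-3,5-bis(tert-butyldimethylsilyloxy)-7-phenylheptanoate | CC(C)(C)OC(=O)C[C@@H](O[Si](C)(C)C(C)(C)C)C[C@H](O[Si](C)(C)C(C)(C)C)CCc1ccccc1 | intermediate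
6 | (3S,5R)-3,5-bis(tert-butyldimethylsilyloxy)-7-phenylheptanal | O=CC[C@@H](O[Si](C)(C)C(C)(C)C)C[C@H](O[Si](C)(C)C(C)(C)C)CCc1ccccc1 | intermediate
7 | (4R,6R,8R)-6,8-bis(tert-butyldimethylsilyloxy)-10-phenyldec-1-en-4-ol (C7–C15 homoallylic alcohol) | C=CC[C@@H](O)C[C@@H](O[Si](C)(C)C(C)(C)C)C[C@H](O[Si](C)(C)C(C)(C)C)CCc1ccccc1 | intermediate
8 | (S)-epichlorohydrin, (2S)-2-(chloromethyl)oxirane | ClC[C@@H]1CO1 | starting material
9 | (2S)-1-chloro-5-(trimethylsilyl)pent-4-yn-2-ol | ClC[C@@H](O)CC#C[Si](C)(C)C | intermediate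
10 | (2S)-2-[3-(trimethylsilyl)prop-2-yn-1-yl]oxirane | C[Si](C)(C)C#CC[C@H]1CO1 | intermediate
11 | (3S)-6-(trimethylsilyl)hex-1-en-5-yn-3-ol | C[Si](C)(C)C#CC[C@@H](C=C)O | intermediate
12 | (3S)-hex-1-en-5-yn-3-ol | C#CC[C@@H](C=C)O | intermediate
13 | dichlorodi(propan-2-yl)silane | CC(C)[Si](Cl)(Cl)C(C)C | starting material
14 | chloro{[(4R,6S,8R)-6,8-bis(tert-butyldimethylsilyloxy)-10-phenyldec-1-en-4-yl]oxy}di(propan-2-yl)silane | C=CC[C@@H](O[Si](Cl)(C(C)C)C(C)C)C[C@@H](O[Si](C)(C)C(C)(C)C)C[C@H](O[Si](C)(C)C(C)(C)C)CCc1ccccc1 | intermediate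
15 | {[(4R,6S,8R)-6,8-bis(tert-butyldimethylsilyloxy)-10-phenyldec-1-en-4-yl]oxy}[(3S)-hex-1-en-5-yn-3-yloxy]di(propan-2-yl)silane | C#CC[C@@H](C=C)O[Si](C(C)C)(C(C)C)O[C@H](CC=C)C[C@@H](O[Si](C)(C)C(C)(C)C)C[C@H](O[Si](C)(C)C(C)(C)C)CCc1ccccc1 | intermediate
16 | lithium acetylide of 15 | [Li+].[C-]#CC[C@@H](C=C)O[Si](C(C)C)(C(C)C)O[C@H](CC=C)C[C@@H](O[Si](C)(C)C(C)(C)C)C[C@H](O[Si](C)(C)C(C)(C)C)CCc1ccccc1 | intermediate
17 | methyl (5S)-5-[({[(4R,6S,8R)-6,8-bis(tert-butyldimethylsilyloxy)-10-phenyldec-1-en-4-yl]oxy}di(propan-2-yl)silyl)oxy]hept-6-en-2-ynoate | COC(=O)C#CC[C@@H](C=C)O[Si](C(C)C)(C(C)C)O[C@H](CC=C)C[C@@H](O[Si](C)(C)C(C)(C)C)C[C@H](O[Si](C)(C)C(C)(C)C)CCc1ccccc1 | intermediate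
18 | methyl (2Z,5S)-5-[({[(4R,6S,8R)-6,8-bis(tert-butyldimethylsilyloxy)-10-phenyldec-1-en-4-yl]oxy}di(propan-2-yl)silyl)oxy]hepta-2,6-dienoate (key-step precursor) | COC(=O)/C=C\C[C@@H](C=C)O[Si](C(C)C)(C(C)C)O[C@H](CC=C)C[C@@H](O[Si](C)(C)C(C)(C)C)C[C@H](O[Si](C)(C)C(C)(C)C)CCc1ccccc1 | intermediate
19 | methyl (2Z)-4-[(4S,5Z,8R)-8-[(2S,4R)-2,4-bis(tert-butyldimethylsilyloxy)-6-phenylhexyl]-2,2-di(propan-2-yl)-1,3-dioxa-2-silacyclooct-5-en-4-yl]but-2-enoate (key-step product) | COC(=O)/C=C\C[C@H]1/C=C\C[C@H](C[C@@H](O[Si](C)(C)C(C)(C)C)C[C@H](O[Si](C)(C)C(C)(C)C)CCc2ccccc2)O[Si](C(C)C)(C(C)C)O1 | intermediate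
20 | methyl (2Z,5S,6Z,9R,11S,13R)-5,9,11,13-tetrahydroxy-15-phenylpentadeca-2,6-dienoate | COC(=O)/C=C\C[C@H](O)/C=C\C[C@@H](O)C[C@@H](O)C[C@H](O)CCc1ccccc1 | intermediate
21 | (6S)-6-[(1Z,4R,6S,8R)-4,6,8-trihydroxy-10-phenyldec-1-en-1-yl]-5,6-dihydro-2H-pyran-2-one | O=C1C=CC[C@@H](/C=C\C[C@@H](O)C[C@@H](O)C[C@H](O)CCc2ccccc2)O1 | target

Total step count: 13. Longest linear sequence: 11 steps (steps 1–6 and 9–13).

Steps most likely to fail

Step 12 (ring-closing metathesis). The eight-membered closure has to engage the hindered allylic C5 vinyl group. Intermolecular metathesis to oligomers, or migration of the allyl double bond before closure, may therefore outrun cyclization. The fallback gives up metathesis for the C6=C7 bond and makes it by a Z-selective Wittig reaction. It sets out from 7 and 12 and comes back to the route at 20.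
- From 7: silylation (TBSOTf, 2,6-lutidine) should give the tris-TBS ether of 7 F1. Ozonolysis with NaBH4 work-up should give the C7 primary alcohol F2. I2, PPh3 and imidazole should give the C7 primary iodide F3, and PPh3 in hot MeCN the triphenylphosphonium iodide F4.
- From 12: TBSCl and imidazole should give the TBS ether of 12 F5. Cleavage of its vinyl group (OsO4 cat., NaIO4, 2,6-lutidine, dioxane/water) should give the (2S)-2-silyloxy pent-4-ynal F6, to be used without storage.
- Coupling and return: NaN(SiMe3)2 in THF at −78 °C should convert F4 into the non-stabilized phosphorus ylide F7, which should add to F6 to give the (6Z)-alkene with terminal alkyne F8. n-BuLi should give the lithium acetylide F9 and ClCO2Me the tetrasilyl ynoate F10. Semihydrogenation under the conditions of step 11 (no terminal alkene is left) should give the (2Z,6Z)-dienoate F11. HF·pyridine should remove the four silyl groups to give 20, which lactonizes to 21 as in step 13.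

Step 11 (semihydrogenation). Poisoned palladium distinguishes an alkyne from a monosubstituted alkene only kinetically. The vinyl and allyl groups of 17 may therefore be hydrogenated along with the ynoate, or the Z-enoate may be reduced further. The fallback changes the order of events so that no terminal alkene is present during hydrogenation. It sets out from 17 and comes back at 19. Ynoate 17 is submitted to the high-dilution ring closure with the catalyst of step 12, which should give the cyclic silaketal ynoate F12. The electron-poor internal alkyne is a poor partner for enyne metathesis and could only close a nine-membered ring. Semihydrogenation of F12, whose only other alkene is the endocyclic cis-alkene, should then give 19.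

Step 9 (mixed silaketal). Hydrolysis of the chlorosilyl ether 14 while the excess dichlorosilane is pumped off, or exchange to symmetrical bis-ethers, may erode the supply of 15. The fallback builds the unsymmetrical O–Si–O unit through an isolable hydridosilane. It sets out from 7 and comes back at 15. Alcohol 7 with chlorodiisopropylsilane (iPr2SiHCl) and imidazole should give the diisopropylsilyl (Si–H) ether of 7 F13, which can be chromatographed. N-Bromosuccinimide in CH2Cl2 at 0 °C should convert its Si–H bond into the bromosilyl ether F14 in the flask, and addition of 12 and imidazole should give 15.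

Further compounds
F1 | step 12 | tris-TBS ether of 7, (4R,6S,8R)-4,6,8-tris(tert-butyldimethylsilyloxy)-10-phenyldec-1-ene | C=CC[C@@H](O[Si](C)(C)C(C)(C)C)C[C@@H](O[Si](C)(C)C(C)(C)C)C[C@H](O[Si](C)(C)C(C)(C)C)CCc1ccccc1
F2 | step 12 | C7 primary alcohol, 3,5,7-tris(tert-butyldimethylsilyloxy)-9-phenylnonan-1-ol, configured as F1 | OCC[C@@H](O[Si](C)(C)C(C)(C)C)C[C@@H](O[Si](C)(C)C(C)(C)C)C[C@H](O[Si](C)(C)C(C)(C)C)CCc1ccccc1
F3 | step 12 | C7 primary iodide, 1-iodo-3,5,7-tris(tert-butyldimethylsilyloxy)-9-phenylnonane, configured as F1 | ICC[C@@H](O[Si](C)(C)C(C)(C)C)C[C@@H](O[Si](C)(C)C(C)(C)C)C[C@H](O[Si](C)(C)C(C)(C)C)CCc1ccccc1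
F4 | step 12 | triphenylphosphonium iodide from F3 | [I-].c1ccccc1[P+](c1ccccc1)(c1ccccc1)CC[C@@H](O[Si](C)(C)C(C)(C)C)C[C@@H](O[Si](C)(C)C(C)(C)C)C[C@H](O[Si](C)(C)C(C)(C)C)CCc1ccccc1
F5 | step 12 | TBS ether of 12, (3S)-3-(tert-butyldimethylsilyloxy)hex-1-en-5-yne | C#CC[C@@H](C=C)O[Si](C)(C)C(C)(C)C
F6 | step 12 | (2S)-2-(tert-butyldimethylsilyloxy)pent-4-ynal | C#CC[C@@H](C=O)O[Si](C)(C)C(C)(C)C
F7 | step 12 | non-stabilized phosphorus ylide from F4 | c1ccccc1P(c1ccccc1)(c1ccccc1)=CC[C@@H](O[Si](C)(C)C(C)(C)C)C[C@@H](O[Si](C)(C)C(C)(C)C)C[C@H](O[Si](C)(C)C(C)(C)C)CCc1ccccc1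
F8 | step 12 | (6Z)-alkene with terminal alkyne, C2–C15 chain with TBS ethers at O5, O9, O11 and O13 | C#CC[C@@H](/C=C\C[C@@H](O[Si](C)(C)C(C)(C)C)C[C@@H](O[Si](C)(C)C(C)(C)C)C[C@H](O[Si](C)(C)C(C)(C)C)CCc1ccccc1)O[Si](C)(C)C(C)(C)C
F9 | step 12 | lithium acetylide of F8 | [Li+].[C-]#CC[C@@H](/C=C\C[C@@H](O[Si](C)(C)C(C)(C)C)C[C@@H](O[Si](C)(C)C(C)(C)C)C[C@H](O[Si](C)(C)C(C)(C)C)CCc1ccccc1)O[Si](C)(C)C(C)(C)C
F10 | step 12 | tetrasilyl ynoate, methyl ester of the C1–C15 chain with C2≡C3 and (6Z) | COC(=O)C#CC[C@@H](/C=C\C[C@@H](O[Si](C)(C)C(C)(C)C)C[C@@H](O[Si](C)(C)C(C)(C)C)C[C@H](O[Si](C)(C)C(C)(C)C)CCc1ccccc1)O[Si](C)(C)C(C)(C)C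
F11 | step 12 | (2Z,6Z)-dienoate, tetra-TBS ether of 20 | COC(=O)/C=C\C[C@@H](/C=C\C[C@@H](O[Si](C)(C)C(C)(C)C)C[C@@H](O[Si](C)(C)C(C)(C)C)C[C@H](O[Si](C)(C)C(C)(C)C)CCc1ccccc1)O[Si](C)(C)C(C)(C)C
F12 | step 11 | cyclic silaketal ynoate, the C2≡C3 analogue of 19 | COC(=O)C#CC[C@H]1/C=C\C[C@H](C[C@@H](O[Si](C)(C)C(C)(C)C)C[C@H](O[Si](C)(C)C(C)(C)C)CCc2ccccc2)O[Si](C(C)C)(C(C)C)O1
F13 | step 9 | diisopropylsilyl (Si–H) ether of 7 | C=CC[C@@H](O[SiH](C(C)C)C(C)C)C[C@@H](O[Si](C)(C)C(C)(C)C)C[C@H](O[Si](C)(C)C(C)(C)C)CCc1ccccc1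
F14 | step 9 | bromosilyl ether, bromo analogue of 14 | C=CC[C@@H](O[Si](Br)(C(C)C)C(C)C)C[C@@H](O[Si](C)(C)C(C)(C)C)C[C@H](O[Si](C)(C)C(C)(C)C)CCc1ccccc1
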